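**Plan**

Ring A is the benzo ring of the dihydrobenzofuran that carries the other benzofuran at C3 (benzofuran 2). Ring B is the benzo ring of the dihydrobenzofuran that carries the 3,5-dihydroxyphenyl group at C3 (benzofuran 1).
Cuts: the seven O–CH3 bonds; then both aryl–alkene bonds of the seven-membered ring (alkene CH to C4 of ring A, alkene C(aryl) to C7 of ring B), which frees 4-ethynylanisole and a bromo bis(dihydrobenzofuran); then C2–C3 of each dihydrobenzofuran (carbene C–H insertion) and the two diaryl ketone C–C bonds (aryl metal plus aldehyde).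
Forward: ring-B diaryl ketone → benzofuran 1 → aryllithium plus ring-A aldehyde → second ketone → benzofuran 2 → cycloheptatriene ring closed last by a one-flask alkyne annulation → demethylation.
Enabling feature: the alkene carbon that bears the 4-oxygenated aryl group can carry positive charge and lies beside C7 of ring B, which is ortho to the furan oxygen and para to the C4 oxygen. C4 of ring A is meta to both ring-A oxygens and can only be bonded through its halide. An arylacetylene therefore bridges the two rings by cross-coupling at ring A and cationic closure at ring B, at the oxidation level that gives the alkene directly.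
Stereochemistry: C3 of each dihydrobenzofuran by catalyst control (enantiomeric dirhodium carboxylates, 3R on ring B and 3S on ring A); C2 of each by acid equilibration to the trans isomer.

Key step: step 13

Assumption: Rh2(PTAD)4 stands for one of the two enantiomers of dirhodium tetrakis[2-(1-adamantyl)-2-phthalimidoacetate]. Whichever delivers the 3R ring is taken for benzofuran 1, and whichever delivers the 3S ring for benzofuran 2; a test insertion shows the sense.
Remark: 3,5-dimethoxyphenylmagnesium chloride is taken as the commercial THF solution.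

**Route**

Step 1
Reactants: 1 4-bromo-2,6-dimethoxybenzaldehyde; 2 3,5-dimethoxyphenylmagnesium chloride
Product: 3 (4-bromo-2,6-dimethoxyphenyl)(3,5-dimethoxyphenyl)methanol (racemic)
Conditions: THF, 0 °C to rt; aq NH4Cl
Reagents that add atoms: none
Why: Grignard addition to the aldehyde gives the diaryl carbinol; its stereocentre forms as a racemate and is erased by the oxidation of step 2.

Step 2
Reactants: 3
Product: 4 (4-bromo-2,6-dimethoxyphenyl)(3,5-dimethoxyphenyl)methanone
Conditions: MnO2 (excess), CH2Cl2, rt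
Reagents that add atoms: none
Why: MnO2 oxidation of a doubly benzylic secondary alcohol should give the diaryl ketone without touching the aryl bromide or the ethers.

Step 3
Reactants: 4
Product: 5 (4-bromo-2-hydroxy-6-methoxyphenyl)(3,5-dimethoxyphenyl)methanone
Conditions: BCl3 (1.2 equiv), CH2Cl2, −78 to 0 °C; then H2O
Reagents that add atoms: none
Why: Chelation-controlled demethylation: BCl3 binds the ketone oxygen and cleaves one of the two equivalent ortho methoxy groups, after which the aryloxyboron chelate protects the second one, and the meta methoxy groups of the other ring are not activated.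

Step 4
Reactants: 5
Product: 6 {4-bromo-2-methoxy-6-[(4-methoxybenzyl)oxy]phenyl}(3,5-dimethoxyphenyl)methanone
Conditions: 4-methoxybenzyl chloride, K2CO3, Bu4NI (cat.), DMF, 60 °C
Reagents that add atoms: 4-methoxybenzyl chloride, COc1ccc(CCl)cc1
Why: Williamson ether synthesis on the phenol; the 4-methoxybenzyl group put on here becomes C2 of benzofuran 1 together with its aryl group.

Step 5
Reactants: 6
Product: 7 {4-bromo-2-methoxy-6-[(4-methoxybenzyl)oxy]phenyl}(3,5-dimethoxyphenyl)methanone hydrazone (E/Z mixture)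
Conditions: N2H4·H2O (excess), AcOH (cat.), n-BuOH, 110 °C
Reagents that add atoms: hydrazine, NN
Why: Hydrazone formation by condensation, driven by excess reagent and heat because both ortho positions of one aryl ring are substituted.

Step 6
Reactants: 7
Product: 10 (2R,3R)-6-bromo-3-(3,5-dimethoxyphenyl)-4-methoxy-2-(4-methoxyphenyl)-2,3-dihydro-1-benzofuran (trans), via diaryldiazomethane 8 (not isolated), via cis-dihydrobenzofuran 9 (not isolated)
Conditions: MnO2, CH2Cl2, 0 °C, filtered; Rh2(PTAD)4 (1 mol %, enantiomer giving the 3R ring), CH2Cl2, −20 °C to rt; then TFA (10 equiv), 0 °C to rt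
Reagents that add atoms: none
Why: MnO2 dehydrogenates the hydrazone to the diaryldiazomethane, the chiral dirhodium carboxylate turns it into a donor/donor carbene that inserts into the benzylic O–CH2 bond (intramolecular carbene C–H insertion; this oxygen- and aryl-activated C–H is preferred over the methoxy C–H) with the catalyst fixing C3 as R and the cis isomer expected first, and TFA then opens and recloses the C2–O bond through the 4-methoxybenzyl cation so that C2 settles in the more stable trans arrangement while C3 is not involved.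

Step 7
Reactants: 11 2-bromo-4,6-dimethoxybenzaldehyde
Product: 12 2-bromo-6-hydroxy-4-methoxybenzaldehyde
Conditions: BCl3 (1.2 equiv), CH2Cl2, −78 to 0 °C; then H2O
Reagents that add atoms: none
Why: Chelation-controlled demethylation with BCl3 removes only the methoxy group ortho to the formyl group; the para one stays.

Step 8
Reactants: 12
Product: 13 2-bromo-4-methoxy-6-[(4-methoxybenzyl)oxy]benzaldehyde
Conditions: 4-methoxybenzyl chloride, K2CO3, DMF, 50 °C
Reagents that add atoms: 4-methoxybenzyl chloride, COc1ccc(CCl)cc1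
Why: Williamson ether synthesis; this 4-methoxybenzyl group becomes C2 of benzofuran 2 with its aryl group.

Step 9
Reactants: 10; 13
Product: 15 {2-bromo-4-methoxy-6-[(4-methoxybenzyl)oxy]phenyl}[(2R,3R)-3-(3,5-dimethoxyphenyl)-4-methoxy-2-(4-methoxyphenyl)-2,3-dihydro-1-benzofuran-6-yl]methanol (both carbinol epimers), via aryllithium 14 (not isolated)
Conditions: n-BuLi (1.05 equiv), THF, −78 °C, 10 min; then 13, −78 to −40 °C; aq NH4Cl
Reagents that add atoms: none
Why: Bromine–lithium exchange at −78 °C is faster than any deprotonation of the dihydrobenzofuran, and the aryllithium adds to the aldehyde faster than it exchanges with the aryl bromide of 13; the carbinol centre disappears in step 10.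

Step 10
Reactants: 15
Product: 16 {2-bromo-4-methoxy-6-[(4-methoxybenzyl)oxy]phenyl}[(2R,3R)-3-(3,5-dimethoxyphenyl)-4-methoxy-2-(4-methoxyphenyl)-2,3-dihydro-1-benzofuran-6-yl]methanone
Conditions: MnO2 (excess), CH2Cl2, rt
Reagents that add atoms: none
Why: MnO2 oxidation of the doubly benzylic alcohol to the diaryl ketone; the 4-methoxybenzyl ether and the dihydrobenzofuran should not be affected.

Step 11
Reactants: 16
Product: 17 hydrazone of ketone 16 (E/Z mixture)
Conditions: N2H4·H2O (excess), AcOH (cat.), n-BuOH, 110 °C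
Reagents that add atoms: hydrazine, NN
Why: Hydrazone formation by condensation, as in step 5.

Step 12
Reactants: 17
Product: 20 (2S,3S)-4-bromo-3-[(2R,3R)-3-(3,5-dimethoxyphenyl)-4-methoxy-2-(4-methoxyphenyl)-2,3-dihydro-1-benzofuran-6-yl]-6-methoxy-2-(4-methoxyphenyl)-2,3-dihydro-1-benzofuran (trans in both rings), via diaryldiazomethane 18 (not isolated), via cis-dihydrobenzofuran 19 (not isolated)
Conditions: MnO2, CH2Cl2, 0 °C, filtered; Rh2(PTAD)4 (1 mol %, enantiomer giving 3S in the new ring), CH2Cl2, −20 °C to rt; then TFA (10 equiv), 0 °C to rt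
Reagents that add atoms: none
Why: Same sequence as step 6 (hydrazone dehydrogenation, dirhodium-catalysed intramolecular carbene C–H insertion, acid epimerisation of C2), now with the enantiomeric catalyst so that catalyst control sets C3 of benzofuran 2 as S, opposite in sense to benzofuran 1 whose distant centres should exert no influence, and TFA again brings C2 to trans.

Step 13
Reactants: 20; 21 4-ethynylanisole
Product: 23 heptamethyl ether of the target, via diarylalkyne 22 (not isolated)
Conditions: Pd(PhCN)2Cl2 (3 mol %), P(t-Bu)3 (6 mol %), CuI (2 mol %), i-Pr2NH (2 equiv), dioxane, rt to 50 °C; volatiles removed in the same flask; CH2Cl2, TFA (10 equiv), 0 °C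
Reagents that add atoms: none
Why: Sonogashira coupling first joins the terminal alkyne carbon of 21 to C4 of ring A (oxidative addition of the C–Br bond to zerovalent palladium, copper acetylide transmetalation, reductive elimination); TFA then protonates alkyne 22 at the carbon just attached to ring A, because only the other carbon carries the 4-methoxyphenyl group that can stabilise an α-aryl alkenyl cation, and C7 of ring B, ortho to the furan oxygen and para to the methoxy group, captures that cation in a Friedel–Crafts alkenylation whose rearomatisation leaves the trisubstituted alkene of 23. The closest known reaction types are the Sonogashira coupling and the acid-induced cyclisation of (4-alkoxyphenyl)ethynyl arenes (intramolecular alkyne hydroarylation). The seven-membered ring closes in the 7-endo-dig mode; the 6-exo-dig alternative would place the charge on the carbon next to ring A, which is meta to both ring-A oxygens and cannot stabilise it. No stereocentre is formed; the four existing ones are not touched by the coupling, and the two C2 centres already sit in the preferred trans arrangement, so reversible opening of a C2–O bond by TFA should not change them. The step needs ring B to react through C7 and not through C5, which is also ortho to the tether: the C4 methoxy group, whose methyl is turned toward C5 by the aryl-bearing C3 next to it, shields C5 and would be twisted out of conjugation by a new bond there, whereas C7 is flanked only by the tied-back ring oxygen. The alkyne oxidation level of 21 delivers the alkene directly, so no later dehydrogenation is needed that could aromatise the dihydrobenzofurans.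

Step 14
Reactants: 23
Product: 24 CNP0325907.1 (target)
Conditions: BBr3 (20 equiv), CH2Cl2, −78 °C to rt; then MeOH, 0 °C
Reagents that add atoms: none
Why: Lewis-acid cleavage of the seven aryl methyl ethers with BBr3; the stereocentres are already in their trans arrangement, so a transient opening at C2 should lead back to the same isomers.

**Compound list**

1 | 4-bromo-2,6-dimethoxybenzaldehyde | COc1cc(Br)cc(OC)c1C=O | starting material
2 | 3,5-dimethoxyphenylmagnesium chloride | COc1cc(OC)cc([Mg]Cl)c1 | starting material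
3 | (4-bromo-2,6-dimethoxyphenyl)(3,5-dimethoxyphenyl)methanol, racemic | COc1cc(OC)cc(C(O)c2c(OC)cc(Br)cc2OC)c1 | intermediate
4 | (4-bromo-2,6-dimethoxyphenyl)(3,5-dimethoxyphenyl)methanone | COc1cc(OC)cc(C(=O)c2c(OC)cc(Br)cc2OC)c1 | intermediate
5 | (4-bromo-2-hydroxy-6-methoxyphenyl)(3,5-dimethoxyphenyl)methanone | COc1cc(OC)cc(C(=O)c2c(O)cc(Br)cc2OC)c1 | intermediate
6 | {4-bromo-2-methoxy-6-[(4-methoxybenzyl)oxy]phenyl}(3,5-dimethoxyphenyl)methanone | COc1ccc(COc2cc(Br)cc(OC)c2C(=O)c2cc(OC)cc(OC)c2)cc1 | intermediate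
7 | hydrazone of 6, E/Z mixture | COc1ccc(COc2cc(Br)cc(OC)c2C(=NN)c2cc(OC)cc(OC)c2)cc1 | intermediate
8 | 5-bromo-2-[diazo(3,5-dimethoxyphenyl)methyl]-1-methoxy-3-[(4-methoxybenzyl)oxy]benzene | COc1ccc(COc2cc(Br)cc(OC)c2C(=[N+]=[N-])c2cc(OC)cc(OC)c2)cc1 | intermediate (not isolated)
9 | (2S,3R)-6-bromo-3-(3,5-dimethoxyphenyl)-4-methoxy-2-(4-methoxyphenyl)-2,3-dihydro-1-benzofuran, cis | Brc1cc(OC)c2c(c1)O[C@H](c1ccc(OC)cc1)[C@@H]2c1cc(OC)cc(OC)c1 | intermediate (not isolated)
10 | (2R,3R)-6-bromo-3-(3,5-dimethoxyphenyl)-4-methoxy-2-(4-methoxyphenyl)-2,3-dihydro-1-benzofuran, trans | Brc1cc(OC)c2c(c1)O[C@@H](c1ccc(OC)cc1)[C@@H]2c1cc(OC)cc(OC)c1 | intermediate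
11 | 2-bromo-4,6-dimethoxybenzaldehyde | COc1cc(Br)c(C=O)c(OC)c1 | starting material
12 | 2-bromo-6-hydroxy-4-methoxybenzaldehyde | COc1cc(O)c(C=O)c(Br)c1 | intermediate
13 | 2-bromo-4-methoxy-6-[(4-methoxybenzyl)oxy]benzaldehyde | COc1ccc(COc2cc(OC)cc(Br)c2C=O)cc1 | intermediate
14 | [(2R,3R)-3-(3,5-dimethoxyphenyl)-4-methoxy-2-(4-methoxyphenyl)-2,3-dihydro-1-benzofuran-6-yl]lithium | [Li]c1cc(OC)c2c(c1)O[C@@H](c1ccc(OC)cc1)[C@@H]2c1cc(OC)cc(OC)c1 | intermediate (not isolated)
15 | {2-bromo-4-methoxy-6-[(4-methoxybenzyl)oxy]phenyl}[(2R,3R)-3-(3,5-dimethoxyphenyl)-4-methoxy-2-(4-methoxyphenyl)-2,3-dihydro-1-benzofuran-6-yl]methanol, both carbinol epimers | COc1ccc(COc2cc(OC)cc(Br)c2C(O)c2cc(OC)c3c(c2)O[C@@H](c2ccc(OC)cc2)[C@@H]3c2cc(OC)cc(OC)c2)cc1 | intermediate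
16 | {2-bromo-4-methoxy-6-[(4-methoxybenzyl)oxy]phenyl}[(2R,3R)-3-(3,5-dimethoxyphenyl)-4-methoxy-2-(4-methoxyphenyl)-2,3-dihydro-1-benzofuran-6-yl]methanone | COc1ccc(COc2cc(OC)cc(Br)c2C(=O)c2cc(OC)c3c(c2)O[C@@H](c2ccc(OC)cc2)[C@@H]3c2cc(OC)cc(OC)c2)cc1 | intermediate
17 | hydrazone of 16, E/Z mixture | COc1ccc(COc2cc(OC)cc(Br)c2C(=NN)c2cc(OC)c3c(c2)O[C@@H](c2ccc(OC)cc2)[C@@H]3c2cc(OC)cc(OC)c2)cc1 | intermediate
18 | diazo compound from 17 (C=N2 in place of C=N–NH2) | COc1ccc(COc2cc(OC)cc(Br)c2C(=[N+]=[N-])c2cc(OC)c3c(c2)O[C@@H](c2ccc(OC)cc2)[C@@H]3c2cc(OC)cc(OC)c2)cc1 | intermediate (not isolated)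
19 | (2R,3S)-4-bromo-3-[(2R,3R)-3-(3,5-dimethoxyphenyl)-4-methoxy-2-(4-methoxyphenyl)-2,3-dihydro-1-benzofuran-6-yl]-6-methoxy-2-(4-methoxyphenyl)-2,3-dihydro-1-benzofuran, cis in the new ring | Brc1cc(OC)cc2c1[C@H](c1cc(OC)c3c(c1)O[C@@H](c1ccc(OC)cc1)[C@@H]3c1cc(OC)cc(OC)c1)[C@H](c1ccc(OC)cc1)O2 | intermediate (not isolated)
20 | (2S,3S)-4-bromo-3-[(2R,3R)-3-(3,5-dimethoxyphenyl)-4-methoxy-2-(4-methoxyphenyl)-2,3-dihydro-1-benzofuran-6-yl]-6-methoxy-2-(4-methoxyphenyl)-2,3-dihydro-1-benzofuran, trans in both rings | Brc1cc(OC)cc2c1[C@H](c1cc(OC)c3c(c1)O[C@@H](c1ccc(OC)cc1)[C@@H]3c1cc(OC)cc(OC)c1)[C@@H](c1ccc(OC)cc1)O2 | intermediate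
21 | 4-ethynylanisole | C#Cc1ccc(OC)cc1 | starting material
22 | (2S,3S)-3-[(2R,3R)-3-(3,5-dimethoxyphenyl)-4-methoxy-2-(4-methoxyphenyl)-2,3-dihydro-1-benzofuran-6-yl]-6-methoxy-2-(4-methoxyphenyl)-4-[(4-methoxyphenyl)ethynyl]-2,3-dihydro-1-benzofuran | COc1ccc(C#Cc2cc(OC)cc3c2[C@H](c2cc(OC)c4c(c2)O[C@@H](c2ccc(OC)cc2)[C@@H]4c2cc(OC)cc(OC)c2)[C@@H](c2ccc(OC)cc2)O3)cc1 | intermediate (not isolated)
23 | heptamethyl ether of 24 (all seven OH as OMe, same ring system and configuration) | COc1ccc(C2=Cc3cc(OC)cc4c3[C@H](c3cc(OC)c5c(c32)O[C@@H](c2ccc(OC)cc2)[C@@H]5c2cc(OC)cc(OC)c2)[C@@H](c2ccc(OC)cc2)O4)cc1 | intermediate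
24 | CNP0325907.1: 5H-dibenzo[a,d]cycloheptene core with a 4-hydroxyphenyl group on the alkene carbon next to ring B, a trans-(2S,3S)-2-(4-hydroxyphenyl)-2,3-dihydrofuran fused to ring A and closed onto the sp3 ring carbon, a trans-(2R,3R)-2-(4-hydroxyphenyl)-3-(3,5-dihydroxyphenyl)-2,3-dihydrofuran fused to ring B, and one free OH on each of rings A and B | Oc1ccc(C2=Cc3cc(O)cc4c3[C@H](c3cc(O)c5c(c32)O[C@@H](c2ccc(O)cc2)[C@@H]5c2cc(O)cc(O)c2)[C@@H](c2ccc(O)cc2)O4)cc1 | target

**Count and risks**

Total step count: 14. Longest linear sequence: 12 steps (steps 1–6 and 9–14).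

Steps most likely to fail:

Step 13. The alkenyl cation may be captured at the wrong ortho carbon of ring B (C5), or take a hydride from the C3–H of benzofuran 2. After closure, acid may also open benzofuran 2 at C2 and let the new alkene trap that cation. Fallback: setting out from 20, a palladium-catalysed ketone α-arylation with 4'-methoxyacetophenone (Pd2(dba)3, Xantphos, K3PO4, toluene, 90 °C) would give the aryl ketone F1, in which the CH2 carbon is bonded to C4 of ring A. Cyclodehydration of F1 (MeSO3H, CH2Cl2, 0 °C) would then close the ring by addition of C7 of ring B to the protonated ketone and loss of water. The carbonyl addition is reversible until water is lost, which should favour the less crowded C7 adduct, and no alkenyl cation is involved. The sequence comes back to the route at 23.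

Step 6 (the same concerns hold for step 12). The di-ortho-substituted carbene may show poor facial selectivity, or be diverted into the neighbouring methoxy C–H bond or into azine formation. Fallback: setting out from 5, acylation with 4-methoxybenzoyl chloride (Et3N, DMAP, CH2Cl2) would give the keto ester F2. Intramolecular reductive keto-ester coupling of McMurry type (TiCl3, Zn, DME, reflux) would give the benzofuran F3. Ionic hydrogenation (Et3SiH, TFA, CH2Cl2) would give the racemic trans-dihydrobenzofuran F4, the acid again equilibrating C2 to trans. Separation of the enantiomers by preparative HPLC on a chiral cellulose carbamate phase comes back to the route at 10.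

Step 14. BBr3 may open the two benzylic C2–O bonds, and the cations may recombine with the alkene or the electron-rich rings; cleavage of seven ethers may also stay incomplete. Fallback: the demethylation is moved ahead of the annulation, where no alkene is present and an opened ring can only reclose. Setting out from 20, BBr3 (CH2Cl2, −78 °C to rt) would give the hexaphenol F5, and TBSCl with imidazole in DMF the hexakis(tert-butyldimethylsilyl) ether F6. The one-flask coupling and TFA closure of step 13, run with commercial tert-butyl(4-ethynylphenoxy)dimethylsilane, would pass through the silylated diarylalkyne F7 (not isolated) to the heptakis(silyl ether) F8. Bu4NF buffered with AcOH (THF, 0 °C) then comes back to the route at 24.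

**Further compounds**

F1 | step 13 | 2-{(2S,3S)-3-[(2R,3R)-3-(3,5-dimethoxyphenyl)-4-methoxy-2-(4-methoxyphenyl)-2,3-dihydro-1-benzofuran-6-yl]-6-methoxy-2-(4-methoxyphenyl)-2,3-dihydro-1-benzofuran-4-yl}-1-(4-methoxyphenyl)ethanone | COc1ccc(C(=O)Cc2cc(OC)cc3c2[C@H](c2cc(OC)c4c(c2)O[C@@H](c2ccc(OC)cc2)[C@@H]4c2cc(OC)cc(OC)c2)[C@@H](c2ccc(OC)cc2)O3)cc1
F2 | step 6 | 5-bromo-2-(3,5-dimethoxybenzoyl)-3-methoxyphenyl 4-methoxybenzoate | COc1ccc(C(=O)Oc2cc(Br)cc(OC)c2C(=O)c2cc(OC)cc(OC)c2)cc1
F3 | step 6 | 6-bromo-3-(3,5-dimethoxyphenyl)-4-methoxy-2-(4-methoxyphenyl)-1-benzofuran | COc1ccc(-c2oc3cc(Br)cc(OC)c3c2-c2cc(OC)cc(OC)c2)cc1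
F4 | step 6 | racemic trans-6-bromo-3-(3,5-dimethoxyphenyl)-4-methoxy-2-(4-methoxyphenyl)-2,3-dihydro-1-benzofuran (10 together with its mirror image) | Brc1cc(OC)c2c(c1)O[C@@H](c1ccc(OC)cc1)[C@@H]2c1cc(OC)cc(OC)c1.Brc1cc(OC)c2c(c1)O[C@H](c1ccc(OC)cc1)[C@H]2c1cc(OC)cc(OC)c1
F5 | step 14 | hexaphenol of 20 (all six OMe as OH, same configuration) | Brc1cc(O)cc2c1[C@H](c1cc(O)c3c(c1)O[C@@H](c1ccc(O)cc1)[C@@H]3c1cc(O)cc(O)c1)[C@@H](c1ccc(O)cc1)O2
F6 | step 14 | hexakis(tert-butyldimethylsilyl) ether of F5 | Brc1cc(O[Si](C)(C)C(C)(C)C)cc2c1[C@H](c1cc(O[Si](C)(C)C(C)(C)C)c3c(c1)O[C@@H](c1ccc(O[Si](C)(C)C(C)(C)C)cc1)[C@@H]3c1cc(O[Si](C)(C)C(C)(C)C)cc(O[Si](C)(C)C(C)(C)C)c1)[C@@H](c1ccc(O[Si](C)(C)C(C)(C)C)cc1)O2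
F7 | step 14 | diarylalkyne from F6 (Br replaced by [4-(tert-butyldimethylsilyloxy)phenyl]ethynyl) | CC(C)(C)[Si](C)(C)Oc1ccc(C#Cc2cc(O[Si](C)(C)C(C)(C)C)cc3c2[C@H](c2cc(O[Si](C)(C)C(C)(C)C)c4c(c2)O[C@@H](c2ccc(O[Si](C)(C)C(C)(C)C)cc2)[C@@H]4c2cc(O[Si](C)(C)C(C)(C)C)cc(O[Si](C)(C)C(C)(C)C)c2)[C@@H](c2ccc(O[Si](C)(C)C(C)(C)C)cc2)O3)cc1
F8 | step 14 | heptakis(tert-butyldimethylsilyl) ether of 24 | CC(C)(C)[Si](C)(C)Oc1ccc(C2=Cc3cc(O[Si](C)(C)C(C)(C)C)cc4c3[C@H](c3cc(O[Si](C)(C)C(C)(C)C)c5c(c32)O[C@@H](c2ccc(O[Si](C)(C)C(C)(C)C)cc2)[C@@H]5c2cc(O[Si](C)(C)C(C)(C)C)cc(O[Si](C)(C)C(C)(C)C)c2)[C@@H](c2ccc(O[Si](C)(C)C(C)(C)C)cc2)O4)cc1
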